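The route rests on cutting ring C at C4a–C4, C4–C3 and O1–C2. A ring A iodide, carbon monoxide and 4-ethynylanisole are then joined and cyclised to the flavone in one palladium-catalysed operation. The step exploits the local symmetry of ring A. With O5 benzylated and O7 and O8a carrying identical groups on either side of the C8 methylene bridge, C4a and C6 are equivalent. Mono-iodination therefore has one outcome, and O8a is the only unblocked oxygen ortho to the new C4 carbonyl. The precursor is this C4a iodide as its O7,O8a-diacetate, already bearing at C8 the hexasubstituted, benzyl-protected ring D dihydrochalcone. O3 is added afterwards, and all benzyl ethers fall in a neutral final hydrogenolysis.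

Key step: step 10

Labels: flavone numbering is used for rings A and C, and ring B is the anisyl ring. Ring D is the hexasubstituted dihydrochalcone ring (primed locants: C1' bears the ketone, C5' the bridge). Ring E is its 4-oxygenated phenyl ring. "Ring D arylmethyl" means [2,4-bis(benzyloxy)-3-{3-[4-(benzyloxy)phenyl]propanoyl}-6-methoxy-5-methylphenyl]methyl.

Assumption: the target has no stereocentre, so the carbinol of step 7 and the epoxide of step 12 are handled as racemates.

Design remarks:
- Ring D holds an enolisable aryl ketone from step 1 onwards. Ring A is therefore delivered as a weakly basic organocerium reagent rather than as the aryllithium itself.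
- The sensitive, very electron-rich iodoresorcinol enters the key step as its diacetate.

Step 1
Reactants: 1 2-methylbenzene-1,3,5-triol; 2 3-(4-hydroxyphenyl)propanoic acid
Product: 3 1-(2,4,6-trihydroxy-3-methylphenyl)-3-(4-hydroxyphenyl)propan-1-one
Conditions: BF3·OEt2 (neat), 85 °C; then H2O
Reagents that add atoms: none
Why: Friedel–Crafts acylation with the acid activated by BF3; C4 and C6 of 1 are equivalent, so only one mono-ketone can form, and the deactivating, boron-chelated acyl group should stop a second acylation.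

Step 2
Reactants: 3 1-(2,4,6-trihydroxy-3-methylphenyl)-3-(4-hydroxyphenyl)propan-1-one
Product: 4 1-(2,6-dihydroxy-4-methoxy-3-methylphenyl)-3-(4-hydroxyphenyl)propan-1-one
Conditions: Me2SO4 (1.0 equiv), K2CO3 (1.0 equiv), acetone, rt → 40 °C
Reagents that add atoms: dimethyl sulfate COS(=O)(=O)OC
Why: Williamson-type O-methylation under acidity control, in which the 4'-hydroxyl para to the ketone is the most acidic and the only ring D hydroxyl free of a hydrogen bond to the carbonyl, the ordinary ring E phenol stays protonated, and the hard electrophile favours O- over C-methylation.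

Step 3
Reactants: 4 1-(2,6-dihydroxy-4-methoxy-3-methylphenyl)-3-(4-hydroxyphenyl)propan-1-one
Product: 5 1-[2,6-bis(benzyloxy)-4-methoxy-3-methylphenyl]-3-[4-(benzyloxy)phenyl]propan-1-one
Conditions: BnBr (3.6 equiv), K2CO3, DMF, 65 °C
Reagents that add atoms: benzyl bromide BrCc1ccccc1
Why: Exhaustive Williamson benzylation in a dipolar aprotic solvent, warm enough to alkylate the chelated 2'- and 6'-hydroxyls, with a base too weak to enolise the ketone.

Step 4
Reactants: 5 1-[2,6-bis(benzyloxy)-4-methoxy-3-methylphenyl]-3-[4-(benzyloxy)phenyl]propan-1-one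
Product: 6 2,4-bis(benzyloxy)-3-{3-[4-(benzyloxy)phenyl]propanoyl}-6-methoxy-5-methylbenzaldehyde
Conditions: POCl3 (1.5 equiv), DMF, 0 °C → rt; then ice–water
Reagents that add atoms: N,N-dimethylformamide CN(C)C=O; water O
Why: Vilsmeier–Haack formylation at C5', the only free ring D position and one activated by two ortho and one para alkoxy groups; ring E is far less activated, no free ortho-hydroxyl is left to divert the reagent into chromone formation at the ketone α-carbon, and haloformylation of the hindered ketone needs heat.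

Step 5
Reactants: 7 phloroglucinol (benzene-1,3,5-triol)
Product: 8 5-(benzyloxy)benzene-1,3-diol
Conditions: 7 (3 equiv), BnBr (1 equiv), K2CO3 (1 equiv), DMF, rt
Reagents that add atoms: benzyl bromide BrCc1ccccc1
Why: Statistical mono-Williamson etherification of three equivalent hydroxyls, with the excess of cheap, water-soluble 7 holding back further benzylation and washing out on work-up.

Step 6
Reactants: 8 5-(benzyloxy)benzene-1,3-diol
Product: 9 1-(benzyloxy)-3,5-bis(methoxymethoxy)benzene
Conditions: MOMCl (2.5 equiv), iPr2NEt, CH2Cl2, 0 °C → rt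
Reagents that add atoms: chloromethyl methyl ether COCCl
Why: Acetal (MOM ether) protection of both phenols, which also installs two cooperating directing groups around C2 for the metalation in step 7.

Step 7
Reactants: 9 1-(benzyloxy)-3,5-bis(methoxymethoxy)benzene; 6 2,4-bis(benzyloxy)-3-{3-[4-(benzyloxy)phenyl]propanoyl}-6-methoxy-5-methylbenzaldehyde
Product: 12 racemic 1-[2,6-bis(benzyloxy)-3-{[4-(benzyloxy)-2,6-bis(methoxymethoxy)phenyl](hydroxy)methyl}-4-methoxy-5-methylphenyl]-3-[4-(benzyloxy)phenyl]propan-1-one, via aryllithium 10 (not isolated), via arylcerium dichloride 11 (not isolated)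
Conditions: 9 (1.3 equiv), n-BuLi, THF, 0 °C; anhydrous CeCl3, −78 °C; 6, −78 → −30 °C; aq NH4Cl
Reagents that add atoms: none
Why: Directed ortho-metalation at the carbon flanked by both MOM ethers, then transmetalation to a weakly basic organocerium reagent whose 1,2-addition should pick the aldehyde over the doubly ortho-substituted, enolisable ketone that an aryllithium would deprotonate; the new carbinol centre forms without control (racemic) and is deleted in step 8.

Step 8
Reactants: 12 racemic diaryl carbinol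
Product: 14 1-[2,6-bis(benzyloxy)-3-{[4-(benzyloxy)-2,6-dihydroxyphenyl]methyl}-4-methoxy-5-methylphenyl]-3-[4-(benzyloxy)phenyl]propan-1-one, via bis-MOM diarylmethane 13 (not isolated)
Conditions: Et3SiH (1.5 equiv), TFA, CH2Cl2, −20 → 0 °C; evaporate; 2 M HCl, MeOH–THF, 45 °C
Reagents that add atoms: none
Why: Ionic hydrogenation, in which the carbinol ionises to a benzhydryl cation stabilised by six oxygen donors and takes hydride from the silane long before the twisted, hindered ketone can react, followed by acid methanolysis of the MOM ethers with formaldehyde trapped as dimethoxymethane.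

Step 9
Reactants: 14 2-(ring D arylmethyl)-5-(benzyloxy)benzene-1,3-diol (same compound as named in step 8)
Product: 16 5-(benzyloxy)-4-iodo-2-(ring D arylmethyl)benzene-1,3-diyl diacetate, via iodoresorcinol 15 (not isolated)
Conditions: NIS (1.0 equiv), MeCN–CH2Cl2, −30 °C, dark; then Ac2O, Et3N, DMAP (cat.), 0 °C → rt
Reagents that add atoms: N-iodosuccinimide O=C1CCC(=O)N1I; acetic anhydride CC(=O)OC(C)=O
Why: Electrophilic aromatic iodination of the most electron-rich ring, whose two C–H positions are mirror-related so that one equivalent of NIS should give a single mono-iodide (ring D has no C–H, ring E is much less activated), followed by acetylation in the same flask, which turns the acid- and air-sensitive iodoresorcinol into a storable, less electron-rich aryl iodide.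

Step 10
Reactants: 16 5-(benzyloxy)-4-iodo-2-(ring D arylmethyl)benzene-1,3-diyl diacetate; 17 4-ethynylanisole; 18 carbon monoxide
Product: 21 5-(benzyloxy)-7-hydroxy-2-(4-methoxyphenyl)-8-(ring D arylmethyl)-4H-chromen-4-one, via diacetoxy ynone 19 (not isolated), via enaminone 20 (not isolated)
Conditions: PdCl2(PPh3)2 (5 mol %), dppp (5 mol %), thiourea (5 mol %), 17 (1.5 equiv), Et2NH, CO (5 bar), 60 °C
Reagents that add atoms: none
Why: PdCl2(PPh3)2 is reduced in the flask to zerovalent palladium, which inserts into the C4a–I bond of 16; CO insertion gives the acyl complex of divalent palladium, and amine-assisted alkynyl transfer from 17 with reductive elimination gives ynone 19 (C4a–C4 and C4–C3). Et2NH then cleaves both acetates and adds to the ynone to give enaminone 20, whose O8a attacks C2 and expels the amine (O1–C2). The closest known reaction type is the carbonylative Sonogashira annulation of 2-iodophenols or their acetates with terminal arylalkynes in secondary amines. Ring C closes in a 6-endo mode, and the addition–elimination on the enaminone is what shuts out the 5-exo closure to an aurone. No stereocentre is formed. The step needs carbonylation to outrun direct alkynylation (no copper, CO pressure, chelating phosphine) and a single sense of closure, which the substrate secures because O5 is benzylated and O7 sits para to C4a, while ring D offers neither a halide nor an aromatic C–H and its hindered ketone ignores the amine.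

Step 11
Reactants: 21 5-(benzyloxy)-7-hydroxy-2-(4-methoxyphenyl)-8-(ring D arylmethyl)-4H-chromen-4-one
Product: 22 5,7-bis(benzyloxy)-2-(4-methoxyphenyl)-8-(ring D arylmethyl)-4H-chromen-4-one
Conditions: BnBr (1.2 equiv), K2CO3, DMF, rt
Reagents that add atoms: benzyl bromide BrCc1ccccc1
Why: Williamson etherification of the only free phenol (O7), needed because a free phenol would not survive the dioxirane of step 12.

Step 12
Reactants: 22 5,7-bis(benzyloxy)-2-(4-methoxyphenyl)-8-(ring D arylmethyl)-4H-chromen-4-one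
Product: 24 5,7-bis(benzyloxy)-3-hydroxy-2-(4-methoxyphenyl)-8-(ring D arylmethyl)-4H-chromen-4-one, via epoxide 23 (not isolated)
Conditions: DMDO (acetone solution, excess), CH2Cl2, 0 °C → rt; concentrate; p-TsOH·H2O (cat.), CH2Cl2, rt
Reagents that add atoms: dimethyldioxirane CC1(C)OO1
Why: Dioxirane epoxidation of the C2–C3 double bond, then acid-catalysed opening at C2 (cation stabilised by O1 and the anisyl ring) and loss of H3, a known flavone-to-flavonol conversion; the two centres of the racemic, necessarily cis-fused epoxide vanish on rearomatisation.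

Step 13
Reactants: 24 5,7-bis(benzyloxy)-3-hydroxy-2-(4-methoxyphenyl)-8-(ring D arylmethyl)-4H-chromen-4-one
Product: 25 4'''-hydroxytrianguletin
Conditions: H2 (1 atm), 10% Pd/C, THF–MeOH, rt
Reagents that add atoms: none
Why: Catalytic hydrogenolysis of the five aryl benzyl ethers under neutral conditions, which should spare the flavonol double bond, the chelated ketone and the methylene bridge, a bond that acid or base can scramble once both flanking rings carry free hydroxyls.

Compound list
1 | 2-methylbenzene-1,3,5-triol | Cc1c(O)cc(O)cc1O | starting material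
2 | 3-(4-hydroxyphenyl)propanoic acid | O=C(O)CCc1ccc(O)cc1 | starting material
3 | 1-(2,4,6-trihydroxy-3-methylphenyl)-3-(4-hydroxyphenyl)propan-1-one | Cc1c(O)cc(O)c(C(=O)CCc2ccc(O)cc2)c1O | intermediate
4 | 1-(2,6-dihydroxy-4-methoxy-3-methylphenyl)-3-(4-hydroxyphenyl)propan-1-one | Cc1c(OC)cc(O)c(C(=O)CCc2ccc(O)cc2)c1O | intermediate
5 | 1-[2,6-bis(benzyloxy)-4-methoxy-3-methylphenyl]-3-[4-(benzyloxy)phenyl]propan-1-one | Cc1c(OC)cc(OCc2ccccc2)c(C(=O)CCc2ccc(OCc3ccccc3)cc2)c1OCc1ccccc1 | intermediate
6 | 2,4-bis(benzyloxy)-3-{3-[4-(benzyloxy)phenyl]propanoyl}-6-methoxy-5-methylbenzaldehyde | Cc1c(OC)c(C=O)c(OCc2ccccc2)c(C(=O)CCc2ccc(OCc3ccccc3)cc2)c1OCc1ccccc1 | intermediate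
7 | phloroglucinol | Oc1cc(O)cc(O)c1 | starting material
8 | 5-(benzyloxy)benzene-1,3-diol | Oc1cc(O)cc(OCc2ccccc2)c1 | intermediate
9 | 1-(benzyloxy)-3,5-bis(methoxymethoxy)benzene | COCOc1cc(OCOC)cc(OCc2ccccc2)c1 | intermediate
10 | [4-(benzyloxy)-2,6-bis(methoxymethoxy)phenyl]lithium | [Li]c1c(OCOC)cc(OCc2ccccc2)cc1OCOC | intermediate
11 | [4-(benzyloxy)-2,6-bis(methoxymethoxy)phenyl]cerium dichloride | Cl[Ce](Cl)c1c(OCOC)cc(OCc2ccccc2)cc1OCOC | intermediate
12 | racemic diaryl carbinol, ring A (bis-MOM, 4-OBn) and ring D joined through CH(OH) | OC(c1c(OCOC)cc(OCc2ccccc2)cc1OCOC)c1c(OC)c(C)c(OCc2ccccc2)c(C(=O)CCc2ccc(OCc3ccccc3)cc2)c1OCc1ccccc1 | intermediate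
13 | 5-(benzyloxy)-1,3-bis(methoxymethoxy)-2-(ring D arylmethyl)benzene | COCOc1cc(OCc2ccccc2)cc(OCOC)c1Cc1c(OC)c(C)c(OCc2ccccc2)c(C(=O)CCc2ccc(OCc3ccccc3)cc2)c1OCc1ccccc1 | intermediate
14 | 5-(benzyloxy)-2-(ring D arylmethyl)benzene-1,3-diol | Oc1cc(OCc2ccccc2)cc(O)c1Cc1c(OC)c(C)c(OCc2ccccc2)c(C(=O)CCc2ccc(OCc3ccccc3)cc2)c1OCc1ccccc1 | intermediate
15 | 5-(benzyloxy)-4-iodo-2-(ring D arylmethyl)benzene-1,3-diol | Oc1cc(OCc2ccccc2)c(I)c(O)c1Cc1c(OC)c(C)c(OCc2ccccc2)c(C(=O)CCc2ccc(OCc3ccccc3)cc2)c1OCc1ccccc1 | intermediate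
16 | 5-(benzyloxy)-4-iodo-2-(ring D arylmethyl)benzene-1,3-diyl diacetate | CC(=O)Oc1cc(OCc2ccccc2)c(I)c(OC(C)=O)c1Cc1c(OC)c(C)c(OCc2ccccc2)c(C(=O)CCc2ccc(OCc3ccccc3)cc2)c1OCc1ccccc1 | intermediate
17 | 4-ethynylanisole | C#Cc1ccc(OC)cc1 | starting material
18 | carbon monoxide | [C-]#[O+] | starting material
19 | 5-(benzyloxy)-4-[3-(4-methoxyphenyl)prop-2-ynoyl]-2-(ring D arylmethyl)benzene-1,3-diyl diacetate | CC(=O)Oc1cc(OCc2ccccc2)c(C(=O)C#Cc2ccc(OC)cc2)c(OC(C)=O)c1Cc1c(OC)c(C)c(OCc2ccccc2)c(C(=O)CCc2ccc(OCc3ccccc3)cc2)c1OCc1ccccc1 | intermediate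
20 | (E)-1-[6-(benzyloxy)-2,4-dihydroxy-3-(ring D arylmethyl)phenyl]-3-(diethylamino)-3-(4-methoxyphenyl)prop-2-en-1-one | Oc1cc(OCc2ccccc2)c(C(=O)/C=C(/N(CC)CC)c2ccc(OC)cc2)c(O)c1Cc1c(OC)c(C)c(OCc2ccccc2)c(C(=O)CCc2ccc(OCc3ccccc3)cc2)c1OCc1ccccc1 | intermediate
21 | 5-(benzyloxy)-7-hydroxy-2-(4-methoxyphenyl)-8-(ring D arylmethyl)-4H-chromen-4-one | COc1ccc(cc1)-c1cc(=O)c2c(OCc3ccccc3)cc(O)c(Cc3c(OC)c(C)c(OCc4ccccc4)c(C(=O)CCc4ccc(OCc5ccccc5)cc4)c3OCc3ccccc3)c2o1 | intermediate
22 | 5,7-bis(benzyloxy)-2-(4-methoxyphenyl)-8-(ring D arylmethyl)-4H-chromen-4-one | COc1ccc(cc1)-c1cc(=O)c2c(OCc3ccccc3)cc(OCc3ccccc3)c(Cc3c(OC)c(C)c(OCc4ccccc4)c(C(=O)CCc4ccc(OCc5ccccc5)cc4)c3OCc3ccccc3)c2o1 | intermediate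
23 | 2,3-epoxide of 22 (oxirane cis-fused across C2–C3; racemic, one enantiomer drawn) | COc1ccc(cc1)[C@]13O[C@@H]3C(=O)c2c(OCc4ccccc4)cc(OCc4ccccc4)c(Cc4c(OC)c(C)c(OCc5ccccc5)c(C(=O)CCc5ccc(OCc6ccccc6)cc5)c4OCc4ccccc4)c2O1 | intermediate
24 | 5,7-bis(benzyloxy)-3-hydroxy-2-(4-methoxyphenyl)-8-(ring D arylmethyl)-4H-chromen-4-one | COc1ccc(cc1)-c1oc2c(Cc3c(OC)c(C)c(OCc4ccccc4)c(C(=O)CCc4ccc(OCc5ccccc5)cc4)c3OCc3ccccc3)c(OCc3ccccc3)cc(OCc3ccccc3)c2c(=O)c1O | intermediate
25 | 4'''-hydroxytrianguletin | COc1ccc(-c2oc3c(Cc4c(O)c(C(=O)CCc5ccc(O)cc5)c(O)c(C)c4OC)c(O)cc(O)c3c(=O)c2O)cc1 | target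

Total step count: 13. Longest linear sequence: 11 (steps 1–4 and 7–13); steps 5 and 6 form the short ring A branch.

Steps most likely to fail

1. Step 10.
- What may go wrong: oxidative addition into a C–I bond flanked by two oxygen substituents on an electron-rich ring may be slow. Reductive loss of iodine, CO-free alkynylation, or interception of the acyl-palladium species by Et2NH could then take over.
- Fallback: it uses neither palladium nor CO and brings in C4 as a formyl carbon. It sets out from 14 and comes back at 20, and hence at 21.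
- Magnesium-mediated ortho-formylation (MgCl2, Et3N, paraformaldehyde, MeCN, reflux) at either of the two equivalent ring A positions should give the dihydroxy aldehyde F1.
- MOMCl/iPr2NEt then gives the bis-MOM aldehyde F2.
- The alkynylmagnesium bromide F3, made from 17 with EtMgBr in THF, should add to the aldehyde and leave the hindered ketone alone, giving the racemic propargylic alcohol F4.
- MnO2 in CH2Cl2 gives the bis-MOM ynone F5, and Et2NH in EtOH adds to it to give the bis-MOM enaminone F6.
- HCl in MeOH removes both acetals to give 20, which should close to 21 in the same medium.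

2. Step 7.
- What may go wrong: addition between two doubly ortho-substituted partners may be so slow that thermal decay of the organocerium reagent or proton transfer from the ketone α-position competes.
- Fallback: the bridge bond is made by cross-coupling at the CH2 oxidation level, so no carbinol and no ionic reduction are needed. It sets out from 6 and 10 and comes back at 13.
- NaBH4 (MeOH–THF, 0 °C) should reduce only the aldehyde, giving the ring D benzylic alcohol F7.
- SOCl2/pyridine (CH2Cl2, 0 °C) gives the ring D benzylic chloride F8, which is used crude.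
- ZnCl2 converts 10 into the ketone-tolerant arylzinc chloride F9.
- Negishi coupling of F8 with F9 (Pd(OAc)2, SPhos, THF, 50 °C) should give 13, which is then taken through the HCl/MeOH half of step 8.

3. Step 12.
- What may go wrong: oxygen transfer to the electron-poor C2–C3 bond is slow. Under the excess of dioxirane required, oxidation of the electron-rich rings A and D or of benzylic C–H bonds may erode the material.
- Fallback: it replaces electrophilic oxygen transfer by deprotonation. It sets out from 22 and comes back at 24.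
- LDA (2.5 equiv, THF, −78 °C) metalates C3; the first equivalent is taken up by the ring D ketone as its enolate, which protects it.
- B(OMe)3 then gives the dimethyl flavon-3-ylboronate F10.
- H2O2/AcOH oxidises the C–B bond to the 3-hydroxyl of 24, and the enolate returns to the ketone on work-up.

Further compounds
F1 | step 10 | 6-(benzyloxy)-2,4-dihydroxy-3-(ring D arylmethyl)benzaldehyde | O=Cc1c(OCc2ccccc2)cc(O)c(Cc2c(OC)c(C)c(OCc3ccccc3)c(C(=O)CCc3ccc(OCc4ccccc4)cc3)c2OCc2ccccc2)c1O
F2 | step 10 | 6-(benzyloxy)-2,4-bis(methoxymethoxy)-3-(ring D arylmethyl)benzaldehyde | O=Cc1c(OCc2ccccc2)cc(OCOC)c(Cc2c(OC)c(C)c(OCc3ccccc3)c(C(=O)CCc3ccc(OCc4ccccc4)cc3)c2OCc2ccccc2)c1OCOC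
F3 | step 10 | [(4-methoxyphenyl)ethynyl]magnesium bromide | Br[Mg]C#Cc1ccc(OC)cc1
F4 | step 10 | racemic 1-[6-(benzyloxy)-2,4-bis(methoxymethoxy)-3-(ring D arylmethyl)phenyl]-3-(4-methoxyphenyl)prop-2-yn-1-ol | OC(C#Cc1ccc(OC)cc1)c1c(OCc2ccccc2)cc(OCOC)c(Cc2c(OC)c(C)c(OCc3ccccc3)c(C(=O)CCc3ccc(OCc4ccccc4)cc3)c2OCc2ccccc2)c1OCOC
F5 | step 10 | 1-[6-(benzyloxy)-2,4-bis(methoxymethoxy)-3-(ring D arylmethyl)phenyl]-3-(4-methoxyphenyl)prop-2-yn-1-one | O=C(C#Cc1ccc(OC)cc1)c1c(OCc2ccccc2)cc(OCOC)c(Cc2c(OC)c(C)c(OCc3ccccc3)c(C(=O)CCc3ccc(OCc4ccccc4)cc3)c2OCc2ccccc2)c1OCOC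
F6 | step 10 | (E)-1-[6-(benzyloxy)-2,4-bis(methoxymethoxy)-3-(ring D arylmethyl)phenyl]-3-(diethylamino)-3-(4-methoxyphenyl)prop-2-en-1-one | COCOc1cc(OCc2ccccc2)c(C(=O)/C=C(/N(CC)CC)c2ccc(OC)cc2)c(OCOC)c1Cc1c(OC)c(C)c(OCc2ccccc2)c(C(=O)CCc2ccc(OCc3ccccc3)cc2)c1OCc1ccccc1
F7 | step 7 | 1-[2,6-bis(benzyloxy)-3-(hydroxymethyl)-4-methoxy-5-methylphenyl]-3-[4-(benzyloxy)phenyl]propan-1-one | OCc1c(OC)c(C)c(OCc2ccccc2)c(C(=O)CCc2ccc(OCc3ccccc3)cc2)c1OCc1ccccc1
F8 | step 7 | 1-[2,6-bis(benzyloxy)-3-(chloromethyl)-4-methoxy-5-methylphenyl]-3-[4-(benzyloxy)phenyl]propan-1-one | ClCc1c(OC)c(C)c(OCc2ccccc2)c(C(=O)CCc2ccc(OCc3ccccc3)cc2)c1OCc1ccccc1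
F9 | step 7 | [4-(benzyloxy)-2,6-bis(methoxymethoxy)phenyl]zinc chloride | Cl[Zn]c1c(OCOC)cc(OCc2ccccc2)cc1OCOC
F10 | step 12 | dimethyl [5,7-bis(benzyloxy)-2-(4-methoxyphenyl)-4-oxo-8-(ring D arylmethyl)-4H-chromen-3-yl]boronate | COc1ccc(cc1)-c1oc2c(Cc3c(OC)c(C)c(OCc4ccccc4)c(C(=O)CCc4ccc(OCc5ccccc5)cc4)c3OCc3ccccc3)c(OCc3ccccc3)cc(OCc3ccccc3)c2c(=O)c1B(OC)OC
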